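**Plan**
Retrosynthesis: after removal of the ring B silyl ether and the C7 methyl ether (C7–O traced back to C7–B), three bonds of ring A are cut at once, C3a–C7a, C4–C5 and C6–C7, as an alkyne [2+2+2] disconnection.
Enabling feature: ring A carries its substituents on alternate carbons (C3 on C3a, propenyl on C5, oxygen on C7) and the ring oxygen O1 on C7a, so ring A and the dihydrofuran unzip into an ynol ether 1,6-diyne, whose three-atom tether O1–C2–C3 already holds both stereocentres, plus the terminal alkyne (E)-pent-3-en-1-yne.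
Forward: ring B is present from the start; the C2–C3 bond joins its aldehyde to a propargyl unit, the alcohol becomes a boron-capped alkynyl ether, and one rhodium-catalysed cyclotrimerisation closes the dihydrofuran ring and ring A together.
Stereochemistry: C2 and C3 are set together (anti, later trans) in a Marshall propargylation controlled by the (R) carbinol centre of a silylbutynol mesylate and are spectators afterwards; the (E) alkene comes from (E)-1-bromoprop-1-ene.
Endgame: C7–B to C7–OH, O-methylation, fluoride desilylation.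

Key step: step 9

Assumption: the allenylzinc addition follows its usual anti-SN2′ then cyclic-SE2′ course, so that (R)-mesylate 4 gives the (1S,2S) anti alcohol 6 (target = trans (2S,3S) isomer; benzofuran numbering O1, C2, C3, C3a, C4–C7, C7a); with the opposite sense the (S)-alcohol would be used.
Abbreviations: Ar = 3,4-dimethoxy-5-[(triisopropylsilyl)oxy]phenyl; B(dan) = boron bound to both nitrogens of naphthalene-1,8-diamine (2,3-dihydro-1H-naphtho[1,8-de][1,3,2]diazaborinin-2-yl).

Step 1
Reactants: 1 3-hydroxy-4,5-dimethoxybenzaldehyde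
Product: 2 3,4-dimethoxy-5-[(triisopropylsilyl)oxy]benzaldehyde
Conditions: TIPSCl, imidazole, DMF, rt
Reagents that add atoms: chlorotri(propan-2-yl)silane, CC(C)[Si](Cl)(C(C)C)C(C)C
Why: Imidazole-assisted silylation of a phenol; the bulky silyl ether is chosen to outlast KH, n-BuLi, carbonate in methanol and dilute acid and still leave with fluoride at the end.

Step 2
Reactants: 3 (R)-4-(trimethylsilyl)but-3-yn-2-ol
Product: 4 (R)-4-(trimethylsilyl)but-3-yn-2-yl methanesulfonate
Conditions: MsCl, Et3N, CH2Cl2, −78 °C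
Reagents that add atoms: methanesulfonyl chloride, CS(=O)(=O)Cl
Why: O-Sulfonylation of a secondary propargylic alcohol, which leaves the (R) carbinol centre untouched and gives the electrophile for the Marshall reaction.

Step 3
Reactants: 2 3,4-dimethoxy-5-[(triisopropylsilyl)oxy]benzaldehyde; 4 (R)-4-(trimethylsilyl)but-3-yn-2-yl methanesulfonate
Product: 6 (1S,2S)-1-Ar-2-methyl-4-(trimethylsilyl)but-3-yn-1-ol, via allenylzinc reagent 5 (not isolated)
Conditions: Pd(OAc)2 (5 mol %), PPh3 (5 mol %), Et2Zn (3 equiv), THF, −78 to −20 °C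
Reagents that add atoms: none
Why: Marshall propargylation, in which zerovalent palladium displaces the mesylate anti in an SN2′ sense, transmetalation gives the (P)-allenylzinc 5, and its cyclic SE2′ addition keeps the aryl group away from the allenyl methyl, so that C2 and C3 of the target are set together as the anti (1S,2S) pair under control of the (R) centre of 4 (any syn isomer is removed by chromatography).

Step 4
Reactants: 6 (1S,2S)-1-Ar-2-methyl-4-(trimethylsilyl)but-3-yn-1-ol; 7 trichloroethene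
Product: 9 [(3S,4S)-4-Ar-4-{[(E)-1,2-dichloroethenyl]oxy}-3-methylbut-1-yn-1-yl]trimethylsilane, via potassium alkoxide 8 (not isolated)
Conditions: KH, THF, 0 °C; then 7, −50 °C to rt
Reagents that add atoms: none
Why: First half of the trichloroethene route to alkynyl ethers, in which alkoxide 8 adds anti to dichloroethyne released from 7 to give the (E)-dichlorovinyl ether without touching C2 or C3, while the silyl cap on the alkyne ensures that only one acetylide can form in step 5.

Step 5
Reactants: 9 [(3S,4S)-4-Ar-4-{[(E)-1,2-dichloroethenyl]oxy}-3-methylbut-1-yn-1-yl]trimethylsilane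
Product: 14 2-({[(1S,2S)-1-Ar-2-methyl-4-(trimethylsilyl)but-3-yn-1-yl]oxy}ethynyl)-B(dan), via chloroalkynyl ether 10 (not isolated), via lithium alkoxyacetylide 11 (not isolated), via lithium alkynyltriisopropoxyborate 12 (not isolated), via diisopropyl alkynylboronate 13 (not isolated)
Conditions: n-BuLi (2.2 equiv), THF, −78 °C; B(OiPr)3, −78 °C; Me3SiCl, −78 to 0 °C; naphthalene-1,8-diamine, 0 °C to rt
Reagents that add atoms: triisopropyl borate, CC(C)OB(OC(C)C)OC(C)C; naphthalene-1,8-diamine, Nc1cccc2cccc(N)c12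
Why: Second half of the trichloroethene route (elimination to 10, lithium–chlorine exchange to 11), then the standard borylation of a lithium acetylide with a borate ester and ligand exchange at boron, where the diamine removes the Lewis acidity of boron so that the C(sp)–B bond should survive the desilylation of step 6, and everything is kept at or below room temperature because secondary alkynyl ethers fragment on heating.

Step 6
Reactants: 14 2-({[(1S,2S)-1-Ar-2-methyl-4-(trimethylsilyl)but-3-yn-1-yl]oxy}ethynyl)-B(dan)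
Product: 15 2-({[(1S,2S)-1-Ar-2-methylbut-3-yn-1-yl]oxy}ethynyl)-B(dan)
Conditions: K2CO3 (0.2 equiv), MeOH–THF, 0 °C
Reagents that add atoms: none
Why: Carbonate-catalysed methanolysis of the alkynyl C–Si bond, under which diamine-capped alkynylboron compounds, ynol ethers and the aryl silyl ether are expected to be stable, frees the terminal alkyne that becomes C4–H.

Step 7
Reactants: 16 (E)-1-bromoprop-1-ene; 17 ethynyltrimethylsilane
Product: 18 trimethyl[(E)-pent-3-en-1-yn-1-yl]silane
Conditions: Pd(PPh3)2Cl2 (2 mol %), CuI (4 mol %), Et3N, THF, rt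
Reagents that add atoms: none
Why: Sonogashira coupling of a vinyl bromide, which proceeds with retention of the (E) geometry and gives a silylated enyne that is easy to purify.

Step 8
Reactants: 18 trimethyl[(E)-pent-3-en-1-yn-1-yl]silane
Product: 19 (E)-pent-3-en-1-yne
Conditions: KF, H2O, DMSO, rt; product swept into a −78 °C trap and taken up in CH2Cl2
Reagents that add atoms: none
Why: Fluoride-promoted protodesilylation of an alkynylsilane in a high-boiling medium, so that the volatile enyne can be removed as it forms and used as a titrated solution.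

Step 9
Reactants: 15 2-({[(1S,2S)-1-Ar-2-methylbut-3-yn-1-yl]oxy}ethynyl)-B(dan); 19 (E)-pent-3-en-1-yne
Product: 20 2-[(2S,3S)-2-Ar-3-methyl-5-[(E)-prop-1-en-1-yl]-2,3-dihydro-1-benzofuran-7-yl]-B(dan)
Conditions: [Rh(cod)2]BF4 (5 mol %), rac-BINAP (5 mol %), H2-activated; 19 (4 equiv), CH2Cl2, rt, slow addition of 15
Reagents that add atoms: none
Why: Proposed new method: oxidative coupling of the ynol ether alkyne and the terminal alkyne of 15 on monovalent rhodium should give a rhodacyclopentadiene and with it the C3a–C7a bond, after which insertion of the triple bond of 19 and reductive elimination form C4–C5 and C6–C7. The closest known reactions are rhodium-catalysed [2+2+2] cycloadditions of ynamide- or ynol-ether-tethered 1,6-diynes with terminal alkynes and cyclotrimerisations of alkynylboronates and alkynylboron amides; new here is their combination in a boron-capped ynol ether diyne with a conjugated enyne partner. The dihydrofuran ring closes in the oxidative coupling (five-membered ring fused to the rhodacycle) and ring A closes in the insertion and reductive elimination. No stereocentre is formed, because C2 and C3 lie in the O1–C2–C3 tether and pass through unchanged, and room temperature guards the secondary ynol ether against retro-ene fragmentation. The step needs regiocontrol (propenyl at C5, not C6) and cross- over self-reaction: the bulky boron amide on the ynol ether terminus should steer the substituted carbon of 19 to the unhindered C4 terminus, and slow addition of 15 to an excess of 19 should suppress diyne oligomerisation.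

Step 10
Reactants: 20 2-[(2S,3S)-2-Ar-3-methyl-5-[(E)-prop-1-en-1-yl]-2,3-dihydro-1-benzofuran-7-yl]-B(dan)
Product: 22 (2S,3S)-2-Ar-3-methyl-5-[(E)-prop-1-en-1-yl]-2,3-dihydro-1-benzofuran-7-ol, via arylboronic acid 21 (not isolated)
Conditions: 2 M aq H2SO4, THF, rt; organic phase then 30% H2O2, aq NaHCO3, 0 °C
Reagents that add atoms: hydrogen peroxide, OO
Why: Acid hydrolysis of the boron amide to boronic acid 21, then peroxide oxidation with migration of the aryl group from boron to oxygen, a sequence that should leave C2, C3 and the alkene untouched provided the acid contact is short and at room temperature.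

Step 11
Reactants: 22 (2S,3S)-2-Ar-3-methyl-5-[(E)-prop-1-en-1-yl]-2,3-dihydro-1-benzofuran-7-ol
Product: 23 {5-[(2S,3S)-7-methoxy-3-methyl-5-[(E)-prop-1-en-1-yl]-2,3-dihydro-1-benzofuran-2-yl]-2,3-dimethoxyphenoxy}triisopropylsilane
Conditions: MeI, K2CO3, acetone, 40 °C
Reagents that add atoms: iodomethane, CI
Why: Williamson methylation of the only free phenol (the ring B phenol is still silylated), which fixes the 7-methoxy group.

Step 12
Reactants: 23 {5-[(2S,3S)-7-methoxy-3-methyl-5-[(E)-prop-1-en-1-yl]-2,3-dihydro-1-benzofuran-2-yl]-2,3-dimethoxyphenoxy}triisopropylsilane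
Product: 24 5-[(2S,3S)-7-methoxy-3-methyl-5-[(E)-prop-1-en-1-yl]-2,3-dihydro-1-benzofuran-2-yl]-2,3-dimethoxyphenol
Conditions: TBAF, AcOH, THF, 0 °C
Reagents that add atoms: none
Why: Fluoride cleavage of the aryl silyl ether, buffered with acetic acid so that the phenoxide is protonated as it forms, should release the target without affecting the alkene or the stereocentres.

**Compound list**
1 | 3-hydroxy-4,5-dimethoxybenzaldehyde | O=Cc1cc(O)c(OC)c(OC)c1 | starting material
2 | 3,4-dimethoxy-5-[(triisopropylsilyl)oxy]benzaldehyde | O=Cc1cc(O[Si](C(C)C)(C(C)C)C(C)C)c(OC)c(OC)c1 | intermediate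
3 | (R)-4-(trimethylsilyl)but-3-yn-2-ol | C[Si](C)(C)C#C[C@@H](C)O | starting material
4 | (R)-4-(trimethylsilyl)but-3-yn-2-yl methanesulfonate | C[Si](C)(C)C#C[C@@H](C)OS(C)(=O)=O | intermediate
5 | (P)-ethyl[1-(trimethylsilyl)buta-1,2-dien-1-yl]zinc | CC([H])=[C@]=C([Zn]CC)[Si](C)(C)C | intermediate (not isolated)
6 | (1S,2S)-1-Ar-2-methyl-4-(trimethylsilyl)but-3-yn-1-ol (anti) | C[Si](C)(C)C#C[C@H](C)[C@@H](c1cc(O[Si](C(C)C)(C(C)C)C(C)C)c(OC)c(OC)c1)O | intermediate
7 | trichloroethene | ClC=C(Cl)Cl | starting material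
8 | potassium (1S,2S)-1-Ar-2-methyl-4-(trimethylsilyl)but-3-yn-1-olate | C[Si](C)(C)C#C[C@H](C)[C@@H](c1cc(O[Si](C(C)C)(C(C)C)C(C)C)c(OC)c(OC)c1)[O-].[K+] | intermediate (not isolated)
9 | [(3S,4S)-4-Ar-4-{[(E)-1,2-dichloroethenyl]oxy}-3-methylbut-1-yn-1-yl]trimethylsilane | C[Si](C)(C)C#C[C@H](C)[C@@H](c1cc(O[Si](C(C)C)(C(C)C)C(C)C)c(OC)c(OC)c1)O/C(Cl)=C\Cl | intermediate
10 | [(3S,4S)-4-Ar-4-[(chloroethynyl)oxy]-3-methylbut-1-yn-1-yl]trimethylsilane | C[Si](C)(C)C#C[C@H](C)[C@@H](c1cc(O[Si](C(C)C)(C(C)C)C(C)C)c(OC)c(OC)c1)OC#CCl | intermediate (not isolated)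
11 | lithium 2-{[(1S,2S)-1-Ar-2-methyl-4-(trimethylsilyl)but-3-yn-1-yl]oxy}ethyn-1-ide | C[Si](C)(C)C#C[C@H](C)[C@@H](c1cc(O[Si](C(C)C)(C(C)C)C(C)C)c(OC)c(OC)c1)OC#C[Li] | intermediate (not isolated)
12 | lithium ({[(1S,2S)-1-Ar-2-methyl-4-(trimethylsilyl)but-3-yn-1-yl]oxy}ethynyl)tri(propan-2-yloxy)borate | C[Si](C)(C)C#C[C@H](C)[C@@H](c1cc(O[Si](C(C)C)(C(C)C)C(C)C)c(OC)c(OC)c1)OC#C[B-](OC(C)C)(OC(C)C)OC(C)C.[Li+] | intermediate (not isolated)
13 | dipropan-2-yl ({[(1S,2S)-1-Ar-2-methyl-4-(trimethylsilyl)but-3-yn-1-yl]oxy}ethynyl)boronate | C[Si](C)(C)C#C[C@H](C)[C@@H](c1cc(O[Si](C(C)C)(C(C)C)C(C)C)c(OC)c(OC)c1)OC#CB(OC(C)C)OC(C)C | intermediate (not isolated)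
14 | 2-({[(1S,2S)-1-Ar-2-methyl-4-(trimethylsilyl)but-3-yn-1-yl]oxy}ethynyl)-2,3-dihydro-1H-naphtho[1,8-de][1,3,2]diazaborinine | C[Si](C)(C)C#C[C@H](C)[C@@H](c1cc(O[Si](C(C)C)(C(C)C)C(C)C)c(OC)c(OC)c1)OC#CB1Nc2cccc3cccc(N1)c23 | intermediate
15 | 2-({[(1S,2S)-1-Ar-2-methylbut-3-yn-1-yl]oxy}ethynyl)-2,3-dihydro-1H-naphtho[1,8-de][1,3,2]diazaborinine | C#C[C@H](C)[C@@H](c1cc(O[Si](C(C)C)(C(C)C)C(C)C)c(OC)c(OC)c1)OC#CB1Nc2cccc3cccc(N1)c23 | intermediate (key-step diyne)
16 | (E)-1-bromoprop-1-ene | C/C=C/Br | starting material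
17 | ethynyltrimethylsilane | C#C[Si](C)(C)C | starting material
18 | trimethyl[(E)-pent-3-en-1-yn-1-yl]silane | C/C=C/C#C[Si](C)(C)C | intermediate
19 | (E)-pent-3-en-1-yne | C/C=C/C#C | intermediate (key-step alkyne)
20 | 2-[(2S,3S)-2-Ar-3-methyl-5-[(E)-prop-1-en-1-yl]-2,3-dihydro-1-benzofuran-7-yl]-2,3-dihydro-1H-naphtho[1,8-de][1,3,2]diazaborinine | C/C=C/c1cc(B3Nc4cccc5cccc(N3)c45)c2c(c1)[C@H](C)[C@@H](c1cc(O[Si](C(C)C)(C(C)C)C(C)C)c(OC)c(OC)c1)O2 | intermediate (key-step product)
21 | [(2S,3S)-2-Ar-3-methyl-5-[(E)-prop-1-en-1-yl]-2,3-dihydro-1-benzofuran-7-yl]boronic acid | C/C=C/c1cc(B(O)O)c2c(c1)[C@H](C)[C@@H](c1cc(O[Si](C(C)C)(C(C)C)C(C)C)c(OC)c(OC)c1)O2 | intermediate (not isolated)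
22 | (2S,3S)-2-Ar-3-methyl-5-[(E)-prop-1-en-1-yl]-2,3-dihydro-1-benzofuran-7-ol | C/C=C/c1cc(O)c2c(c1)[C@H](C)[C@@H](c1cc(O[Si](C(C)C)(C(C)C)C(C)C)c(OC)c(OC)c1)O2 | intermediate
23 | {5-[(2S,3S)-7-methoxy-3-methyl-5-[(E)-prop-1-en-1-yl]-2,3-dihydro-1-benzofuran-2-yl]-2,3-dimethoxyphenoxy}triisopropylsilane | C/C=C/c1cc(OC)c2c(c1)[C@H](C)[C@@H](c1cc(O[Si](C(C)C)(C(C)C)C(C)C)c(OC)c(OC)c1)O2 | intermediate
24 | 5-[(2S,3S)-7-methoxy-3-methyl-5-[(E)-prop-1-en-1-yl]-2,3-dihydro-1-benzofuran-2-yl]-2,3-dimethoxyphenol | C/C=C/c1cc(OC)c2c(c1)[C@H](C)[C@@H](c1cc(O)c(OC)c(OC)c1)O2 | target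

**Step count and risks**
Total step count: 12. Longest linear sequence: 9 steps (steps 1, 3, 4, 5, 6, 9, 10, 11, 12).

Steps most likely to fail:

Step 9. What may go wrong: self-oligomerisation of the enyne or of the diyne outrunning the cross-cycloaddition, insertion of 19 in the reverse orientation, or fragmentation of the ynol ether before the rhodacycle forms. Fallback (known chemistry only; sets out from 2, returns at 23):
- Julia–Kocienski ethylidenation of 2 (5-(ethylsulfonyl)-1-phenyl-1H-tetrazole, KN(SiMe3)2, DME, −60 °C to rt) should give triisopropyl{2,3-dimethoxy-5-[(E)-prop-1-en-1-yl]phenoxy}silane F1.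
- Palladium-catalysed oxyarylation of F1 with commercial 4-hydroxy-3-iodo-5-methoxybenzaldehyde (Pd(OAc)2, Ag2CO3, acetone, 60 °C) adds the aryl group to the methyl-bearing alkene carbon and closes the phenol oxygen onto the benzylic carbon. It should give racemic trans-2-Ar-7-methoxy-3-methyl-2,3-dihydro-1-benzofuran-5-carbaldehyde F2.
- Preparative chromatography on a chiral stationary phase then isolates (2S,3S)-2-Ar-7-methoxy-3-methyl-2,3-dihydro-1-benzofuran-5-carbaldehyde F3.
- A second Julia–Kocienski ethylidenation turns the formyl group into the (E)-propenyl group and delivers 23.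
- This path gives up the cyclotrimerisation and the reagent-controlled stereochemistry and relies on resolution.

Step 5. What may go wrong: breakdown of the electron-rich alkynylboron species (oligomerisation or protonolysis of the tricoordinate boronate) before the diamine has capped boron, or competing deprotonation at the benzylic C–H by n-BuLi. Fallback (sets out from 9, returns at 14):
- Boron is kept tetracoordinate until it is capped. 9 is lithiated and borate 12 is formed as in step 5, but 12 is then treated with aqueous KHF2 (acetone, 0 °C, short contact). This gives potassium ({[(1S,2S)-1-Ar-2-methyl-4-(trimethylsilyl)but-3-yn-1-yl]oxy}ethynyl)trifluoroborate F4, a salt that can be isolated and stored.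
- Me3SiCl and naphthalene-1,8-diamine (Et3N, MeCN, rt) then exchange fluoride for the diamine and give 14.

Step 10. What may go wrong: acid-induced protonation of the propenyl arene (hydration, dimerisation) or reversible ionisation of the benzylic C2–O1 bond while the boron amide is hydrolysed. Fallback (sets out from 15, returns at 23):
- The double bond is kept out of conjugation until the acid step is over. Cyclotrimerisation of 15 with commercial pent-1-en-4-yne under the conditions of step 9 should give 2-[(2S,3S)-2-Ar-3-methyl-5-(prop-2-en-1-yl)-2,3-dihydro-1-benzofuran-7-yl]-2,3-dihydro-1H-naphtho[1,8-de][1,3,2]diazaborinine F5.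
- Hydrolysis and oxidation as in step 10 proceed through [(2S,3S)-2-Ar-3-methyl-5-(prop-2-en-1-yl)-2,3-dihydro-1-benzofuran-7-yl]boronic acid F6 (not isolated) to (2S,3S)-2-Ar-3-methyl-5-(prop-2-en-1-yl)-2,3-dihydro-1-benzofuran-7-ol F7.
- Methylation as in step 11 gives {5-[(2S,3S)-7-methoxy-3-methyl-5-(prop-2-en-1-yl)-2,3-dihydro-1-benzofuran-2-yl]-2,3-dimethoxyphenoxy}triisopropylsilane F8.
- Isomerisation with RuHCl(CO)(PPh3)3 (toluene, 80 °C) moves the allyl double bond into conjugation, mainly as the (E) isomer, and gives 23.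

**Further compounds**
F1 | step 9 | triisopropyl{2,3-dimethoxy-5-[(E)-prop-1-en-1-yl]phenoxy}silane | C/C=C/c1cc(O[Si](C(C)C)(C(C)C)C(C)C)c(OC)c(OC)c1
F2 | step 9 | racemic trans-2-Ar-7-methoxy-3-methyl-2,3-dihydro-1-benzofuran-5-carbaldehyde (both enantiomers) | O=Cc1cc(OC)c2c(c1)[C@H](C)[C@@H](c1cc(O[Si](C(C)C)(C(C)C)C(C)C)c(OC)c(OC)c1)O2.O=Cc1cc(OC)c2c(c1)[C@@H](C)[C@H](c1cc(O[Si](C(C)C)(C(C)C)C(C)C)c(OC)c(OC)c1)O2
F3 | step 9 | (2S,3S)-2-Ar-7-methoxy-3-methyl-2,3-dihydro-1-benzofuran-5-carbaldehyde | O=Cc1cc(OC)c2c(c1)[C@H](C)[C@@H](c1cc(O[Si](C(C)C)(C(C)C)C(C)C)c(OC)c(OC)c1)O2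
F4 | step 5 | potassium ({[(1S,2S)-1-Ar-2-methyl-4-(trimethylsilyl)but-3-yn-1-yl]oxy}ethynyl)trifluoroborate | C[Si](C)(C)C#C[C@H](C)[C@@H](c1cc(O[Si](C(C)C)(C(C)C)C(C)C)c(OC)c(OC)c1)OC#C[B-](F)(F)F.[K+]
F5 | step 10 | 2-[(2S,3S)-2-Ar-3-methyl-5-(prop-2-en-1-yl)-2,3-dihydro-1-benzofuran-7-yl]-2,3-dihydro-1H-naphtho[1,8-de][1,3,2]diazaborinine | C=CCc1cc(B3Nc4cccc5cccc(N3)c45)c2c(c1)[C@H](C)[C@@H](c1cc(O[Si](C(C)C)(C(C)C)C(C)C)c(OC)c(OC)c1)O2
F6 | step 10 | [(2S,3S)-2-Ar-3-methyl-5-(prop-2-en-1-yl)-2,3-dihydro-1-benzofuran-7-yl]boronic acid | C=CCc1cc(B(O)O)c2c(c1)[C@H](C)[C@@H](c1cc(O[Si](C(C)C)(C(C)C)C(C)C)c(OC)c(OC)c1)O2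
F7 | step 10 | (2S,3S)-2-Ar-3-methyl-5-(prop-2-en-1-yl)-2,3-dihydro-1-benzofuran-7-ol | C=CCc1cc(O)c2c(c1)[C@H](C)[C@@H](c1cc(O[Si](C(C)C)(C(C)C)C(C)C)c(OC)c(OC)c1)O2
F8 | step 10 | {5-[(2S,3S)-7-methoxy-3-methyl-5-(prop-2-en-1-yl)-2,3-dihydro-1-benzofuran-2-yl]-2,3-dimethoxyphenoxy}triisopropylsilane | C=CCc1cc(OC)c2c(c1)[C@H](C)[C@@H](c1cc(O[Si](C(C)C)(C(C)C)C(C)C)c(OC)c(OC)c1)O2
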